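**Plan**

- Cuts, in retrosynthetic order: the three ester C–O bonds; C13–C16 (ring D); C8–C15; C8=C14 and C9–C11 (ring C); C6–C8 (ring B); then C1–C10 together with C5–C6 (ring A); C5=C10; C4–CH3; C3–C4.
- Forward order: acyclic C3/C4 pair → unsaturated δ-lactone in which C20 is tied to C3 through oxygen (a temporary ring) → ring A → ring B → ring C → ring D → triacid.
- Enabling feature: C10 is quaternary, carries the C20 carboxyl and lies 1,4 to C3 across ring A. With C20 held as a lactone on an allylic C3–O bond and C1=C2 as a vinyl group on C3, the C10 ester enolate and C1 are the two ends of the 1,5-diene C10=C20–O–C3–C2=C1. Its [3,3] shift closes ring A and sets the C20 acid free.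
- Stereochemistry: C3 from an Evans aldol; C4 relayed from C3 (Fráter–Seebach methylation); C5 by conjugate addition anti to the C3 vinyl and C4 methyl groups; C10 by chirality transfer from the C3–O bond through a boat transition state; C6 and C9 under thermodynamic control; C8 by conjugate addition that forms the cis-hydrindanone; C13 by the bridging geometry.

Key step: step 11

Remark: atoms are numbered as in the gibberellane skeleton (C19 and C20 are the carboxyls on C4 and C10, C7 the carboxyl on C6); C6 and C9 are epimerisable in 24–28 and are taken to settle as the natural epimers.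

**Step 1**
Reactants: 1 3-[(4-methoxybenzyl)oxy]propanoic acid; 2 (S)-4-benzyl-1,3-oxazolidin-2-one
Product: 3 (S)-4-benzyl-3-{3-[(4-methoxybenzyl)oxy]propanoyl}-1,3-oxazolidin-2-one
Conditions: PivCl, Et3N, THF, −20 °C; then 2, LiCl, rt
Reagents that add atoms: none
Why: N-acylation of the oxazolidinone through the mixed pivalic anhydride is the standard entry to Evans imides and creates no stereocenter.

**Step 2**
Reactants: 3 (S)-4-benzyl-3-{3-[(4-methoxybenzyl)oxy]propanoyl}-1,3-oxazolidin-2-one; 4 acrolein
Product: 5 (S)-4-benzyl-3-[(2S,3R)-3-hydroxy-2-{[(4-methoxybenzyl)oxy]methyl}pent-4-enoyl]-1,3-oxazolidin-2-one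
Conditions: Bu2BOTf, i-Pr2NEt, CH2Cl2, 0 °C; 4, −78 → 0 °C; pH 7 buffer, MeOH, H2O2
Reagents that add atoms: none
Why: Evans syn-aldol reaction, in which the (Z)-boron enolate reacts through a closed Zimmerman–Traxler transition state on the face away from the benzyl group and so sets the carbinol carbon (the future C3) as R, while the α-center formed with it is erased in step 4.

**Step 3**
Reactants: 5 (S)-4-benzyl-3-[(2S,3R)-3-hydroxy-2-{[(4-methoxybenzyl)oxy]methyl}pent-4-enoyl]-1,3-oxazolidin-2-one
Product: 6 methyl (2S,3R)-3-hydroxy-2-{[(4-methoxybenzyl)oxy]methyl}pent-4-enoate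
Conditions: NaOMe, MeOH, 0 °C
Reagents that add atoms: methanol (CO)
Why: Methanolysis of the exocyclic imide carbonyl at 0 °C should release the methyl ester and the recoverable auxiliary without retro-aldol cleavage and without touching a stereocenter.

**Step 4**
Reactants: 6 methyl (2S,3R)-3-hydroxy-2-{[(4-methoxybenzyl)oxy]methyl}pent-4-enoate
Product: 7 methyl (2S,3R)-3-hydroxy-2-{[(4-methoxybenzyl)oxy]methyl}-2-methylpent-4-enoate
Conditions: LiN(i-Pr)2 (LDA, 2.2 equiv), THF, −78 → −20 °C; MeI, DMPU, −78 → −10 °C
Reagents that add atoms: iodomethane (CI)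
Why: Fráter–Seebach alkylation, in which iodomethane approaches the lithium-chelated alkoxide–enolate dianion anti to the vinyl group on the carbinol carbon, so that the quaternary C4 should form as 2S with methyl and vinyl on the same side of the later lactone ring, the low temperature holding back β-elimination of the ether.

**Step 5**
Reactants: 8 triethyl phosphonoacetate; 9 benzyl 2-bromoethyl ether
Product: 10 ethyl 4-(benzyloxy)-2-(diethoxyphosphoryl)butanoate (racemic)
Conditions: NaH, DMF, 0 °C; then 9, 60 °C
Reagents that add atoms: none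
Why: SN2 C-alkylation of the stabilised phosphonoacetate anion by a primary bromide, the new center being racemic and lost again in step 10.

**Step 6**
Reactants: 10 ethyl 4-(benzyloxy)-2-(diethoxyphosphoryl)butanoate
Product: 11 4-(benzyloxy)-2-(diethoxyphosphoryl)butanoic acid (racemic)
Conditions: LiOH·H2O, THF/H2O, 0 °C → rt; aq. HCl
Reagents that add atoms: lithium hydroxide ([Li+].[OH-])
Why: Saponification of the carboxylic ethyl ester, which is far faster than hydrolysis of the diethyl phosphonate.

**Step 7**
Reactants: 7 methyl (2S,3R)-3-hydroxy-2-{[(4-methoxybenzyl)oxy]methyl}-2-methylpent-4-enoate; 11 4-(benzyloxy)-2-(diethoxyphosphoryl)butanoic acid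
Product: 12 methyl (2S,3R)-3-{[4-(benzyloxy)-2-(diethoxyphosphoryl)butanoyl]oxy}-2-{[(4-methoxybenzyl)oxy]methyl}-2-methylpent-4-enoate (both epimers at the phosphorus-bearing carbon)
Conditions: DCC, DMAP (cat.), CH2Cl2, 0 °C → rt
Reagents that add atoms: none
Why: Steglich esterification of the hindered secondary allylic alcohol ties the phosphonate (future C10 and C20 with the C9–C8 arm) to the C3 oxygen with retention at C3.

**Step 8**
Reactants: 12 the phosphonoacyl ester of 7
Product: 13 methyl (2S,3R)-3-{[4-(benzyloxy)-2-(diethoxyphosphoryl)butanoyl]oxy}-2-(hydroxymethyl)-2-methylpent-4-enoate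
Conditions: DDQ, CH2Cl2/pH 7 buffer, 0 °C
Reagents that add atoms: none
Why: Oxidative cleavage of the p-methoxybenzyl ether by DDQ, which should spare the benzyl ether, the vinyl group and the esters.

**Step 9**
Reactants: 13 the primary alcohol
Product: 14 methyl (2R,3R)-3-{[4-(benzyloxy)-2-(diethoxyphosphoryl)butanoyl]oxy}-2-formyl-2-methylpent-4-enoate
Conditions: Dess–Martin periodinane, CH2Cl2, rt
Reagents that add atoms: none
Why: Dess–Martin oxidation of the neopentyl primary alcohol gives the aldehyde (future C5), which cannot enolise or epimerise because C4 is quaternary.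

**Step 10**
Reactants: 14 the phosphonate aldehyde
Product: 15 methyl (2R,3S)-5-[2-(benzyloxy)ethyl]-2-ethenyl-3-methyl-6-oxo-3,6-dihydro-2H-pyran-3-carboxylate
Conditions: LiCl, DBU, MeCN, rt, high dilution
Reagents that add atoms: none
Why: Intramolecular Horner–Wadsworth–Emmons olefination closes the α-substituted α,β-unsaturated δ-lactone, the ring enforcing the Z geometry of C5=C10 and leaving C3 and C4 untouched.

**Step 11**
Reactants: 15 methyl (2R,3S)-5-[2-(benzyloxy)ethyl]-2-ethenyl-3-methyl-6-oxo-3,6-dihydro-2H-pyran-3-carboxylate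
Product: 18 (1R,2S,3R)-1-[2-(benzyloxy)ethyl]-2-ethenyl-3-(methoxycarbonyl)-3-methylcyclohex-4-ene-1-carboxylic acid, via silyl ketene acetal 16 (not isolated), via silyl ester 17 (not isolated)
Conditions: CH2=CHMgBr, CuBr·SMe2 (10 mol%), TMSCl, HMPA, THF, −78 °C; Et3N, hexane, filtration; PhMe, 110 °C; then 1 M HCl, THF, rt
Reagents that add atoms: vinylmagnesium bromide (C=C[Mg]Br); chlorotrimethylsilane (C[Si](C)(C)Cl)
Why: Proposed new method: copper-catalysed, chlorosilane-accelerated 1,4-addition of the vinyl Grignard reagent to C5 delivers the C10 enolate regiospecifically as silyl ketene acetal 16, which on heating undergoes an Ireland–Claisen [3,3] shift along C10=C20–O–C3–C2=C1 that forms C1–C10, breaks O–C3 and turns the lactone into the C20 silyl ester on a new cyclohexene (ring A). The closest known reaction types are the conjugate addition/Ireland–Claisen cascade of allyl acrylates and the lactone-enolate Claisen rearrangement of 6-alkenyl δ-lactone silyl ketene acetals; their union in one flask on an unsaturated lactone is the new element, and it needs no base-mediated enolisation. Ring A closes not by an exo or endo attack but by a sigmatropic transposition through the boat-like, bicyclo[2.2.2]octane-shaped transition state that the six-membered lactone enforces. C5 is set in the addition, which should occur by axial attack anti to the pseudoaxial C18 methyl and trans to the pseudoequatorial C3 vinyl group; C10 is set by suprafacial chirality transfer from the C3–O bond, C1 being delivered to the enolate face that carries the C3 vinyl group, so that C20 ends syn-diaxial to the C19 ester and the C9 arm equatorial, trans to the C5 vinyl group. The step needs 1,4- over 1,2-addition and over SN2′ opening of the allylic carboxylate, which the copper catalyst with TMSCl at −78 °C should secure, and it needs a single enolate, which is guaranteed because C19 has no α-hydrogen and the enolate is born at C10. The trimethylsilyl group travels through 16 and 17 only and leaves as trimethylsilanol in the acidic work-up.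

**Step 12**
Reactants: 18 the ring-A acid
Product: 19 dimethyl (1R,2S,3R)-1-[2-(benzyloxy)ethyl]-2-ethenyl-3-methylcyclohex-4-ene-1,3-dicarboxylate
Conditions: TMSCHN2, PhMe/MeOH, 0 °C
Reagents that add atoms: trimethylsilyldiazomethane (C[Si](C)(C)C=[N+]=[N-])
Why: O-methylation of the hindered tertiary carboxylic acid by trimethylsilyldiazomethane in the presence of methanol needs no acyl substitution at the neopentyl C20 and gives the diester in which C19 and C20 are protected alike.

**Step 13**
Reactants: 19 the ring-A diester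
Product: 20 dimethyl (1R,2S,3R)-1-[2-(benzyloxy)ethyl]-2-(2-hydroxyethyl)-3-methylcyclohex-4-ene-1,3-dicarboxylate
Conditions: 9-BBN, THF, 0 °C → rt; then aq. NaOH, H2O2, 0 °C
Reagents that add atoms: hydrogen peroxide (OO)
Why: Anti-Markovnikov hydroboration–oxidation with 9-BBN, which takes the monosubstituted vinyl group far faster than the cis-disubstituted ring alkene, places the hydroxyl on C7.

**Step 14**
Reactants: 20 the C7 alcohol
Product: 21 dimethyl (1R,2R,3R)-1,2-bis(2-hydroxyethyl)-3-methylcyclohexane-1,3-dicarboxylate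
Conditions: H2 (1 atm), Pd/C, EtOAc/MeOH, rt; filtered and used at once
Reagents that add atoms: none
Why: Heterogeneous catalytic hydrogenation saturates C2=C3 and hydrogenolyses the benzyl ether in one operation without forming a stereocenter, and the neutral diol is taken on at once so that its hydroxyethyl arms have little time to lactonise onto the hindered esters.

**Step 15**
Reactants: 21 the diol
Product: 22 2,2'-[(1R,2R,3R)-1,3-bis(methoxycarbonyl)-3-methylcyclohexane-1,2-diyl]diacetic acid
Conditions: TEMPO (cat.), NaOCl (cat.), NaClO2, MeCN/phosphate buffer (pH 6.7), 35 °C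
Reagents that add atoms: sodium chlorite ([Na+].[O-]Cl=O)
Why: TEMPO-catalysed chlorite oxidation under buffered conditions converts both primary alcohols into the carboxylic acids C7 and C8 without touching the tertiary esters.

**Step 16**
Reactants: 22 the diacid
Product: 23 dimethyl (1R,2R,3R)-1,2-bis(2-methoxy-2-oxoethyl)-3-methylcyclohexane-1,3-dicarboxylate
Conditions: TMSCHN2, PhMe/MeOH, 0 °C
Reagents that add atoms: trimethylsilyldiazomethane (C[Si](C)(C)C=[N+]=[N-])
Why: Diazoalkane-type esterification under neutral conditions gives the tetraester needed for the Dieckmann closure.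

**Step 17**
Reactants: 23 the tetraester
Product: 24 ring-B β-keto ester (trans-fused A/B hydrindanone with the ketone at C8 and the ester on C6)
Conditions: KOt-Bu, THF, 0 °C → rt; AcOH
Reagents that add atoms: none
Why: Dieckmann condensation between the trans-diequatorial acetate arms closes ring B (C6–C8); it is reversible and should rest in the enolate that carries the ester on C6, next to tertiary C5, not on C9, next to quaternary C10, while C19 and C20 have no α-hydrogen and stay out.

**Step 18**
Reactants: 24 ring-B β-keto ester; 25 2-(2-bromoethyl)-2-methyl-1,3-dioxolane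
Product: 26 C9-alkylated β-keto ester carrying the 2-(2-methyl-1,3-dioxolan-2-yl)ethyl chain (C11–C14)
Conditions: LiN(i-Pr)2 (LDA, 2.2 equiv), THF/HMPA, −78 → 0 °C; 25, 0 °C → rt
Reagents that add atoms: none
Why: γ-Alkylation of the β-keto ester dianion, whose second and more reactive enolate carbon is C9, the only remaining α-position of the C8 ketone, so the masked 3-oxobutyl chain enters there; C9 is epimerisable and is fixed in step 19.

**Step 19**
Reactants: 26 the ketal
Product: 28 tricyclic enone triester (rings A B C; C13 ketone conjugated to C8=C14), via diketone 27 (not isolated)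
Conditions: 2 M HCl, THF, rt; then TsOH·H2O (cat.), PhH, reflux (Dean–Stark)
Reagents that add atoms: water (O)
Why: Acetal hydrolysis then acid-catalysed intramolecular aldol condensation of the methyl ketone (C14) onto the C8 ketone (Robinson-type cyclodehydration) closes ring C; under these equilibrating conditions C9 should take, through the dienol, the pseudoequatorial orientation with C11 cis to the axial C20 ester (the arrangement favoured next to the angular carbon of a trans-hydrindane) and C6 the ester trans to C4.

**Step 20**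
Reactants: 28 the tricyclic enone
Product: 29 C8-propargyl C13-ketone triester (cis-fused rings B and C)
Conditions: TiCl4, CH2=C=CHSnBu3, CH2Cl2, −78 °C; then NaOMe (cat.), MeOH, 0 °C
Reagents that add atoms: allenyltributylstannane (C=C=C[Sn](CCCC)(CCCC)CCCC)
Why: Lewis-acid-promoted conjugate propargylation by SE2′ transfer from the allenylstannane, in which axial attack at C8 of the ring-C half-chair should give the cis-fused hydrindanone with the propargyl group on the face of H9 and away from the axial C20 ester, setting the C8 quaternary center, while the brief methoxide treatment leaves C6 as the more stable ester trans to C4.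

**Step 21**
Reactants: 29 the propargyl ketone
Product: 30 trimethyl ent-13-hydroxygibberell-16-ene-7,19,20-trioate (trimethyl ester of the target)
Conditions: SmI2, HMPA, t-BuOH, THF, 0 °C
Reagents that add atoms: none
Why: Ketyl–alkyne reductive cyclisation (5-exo-dig), in which the C13 ketyl adds to C16 of the propargyl arm, which can bridge only on its own face of ring C, so the bicyclo[3.2.1]octane should form with the bridgehead C13 hydroxyl and the C16 exocyclic methylene directly and the esters stay inert.

**Step 22**
Reactants: 30 trimethyl ent-13-hydroxygibberell-16-ene-7,19,20-trioate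
Product: 31 ent-13-hydroxygibberell-16-ene-7,19,20-trioic acid (the target gibberellin triacid)
Conditions: n-PrSLi, HMPA, 25 → 50 °C; aq. HCl to pH 3
Reagents that add atoms: none
Why: SN2 O-demethylation of the three methyl esters by thiolate cleaves the hindered C19 and C20 esters without acyl attack or strong acid, so the acid-labile 13-hydroxy-16-ene unit and all stereocenters should survive.

**Compound list**

1 | 3-[(4-methoxybenzyl)oxy]propanoic acid | COc1ccc(COCCC(=O)O)cc1 | starting material
2 | (S)-4-benzyl-1,3-oxazolidin-2-one | O=C1N[C@@H](Cc2ccccc2)CO1 | starting material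
3 | (S)-4-benzyl-3-{3-[(4-methoxybenzyl)oxy]propanoyl}-1,3-oxazolidin-2-one | COc1ccc(COCCC(=O)N2[C@@H](Cc3ccccc3)COC2=O)cc1 | intermediate
4 | acrolein | C=CC=O | starting material
5 | (S)-4-benzyl-3-[(2S,3R)-3-hydroxy-2-{[(4-methoxybenzyl)oxy]methyl}pent-4-enoyl]-1,3-oxazolidin-2-one | C=C[C@@H](O)[C@H](COCc1ccc(OC)cc1)C(=O)N1[C@@H](Cc2ccccc2)COC1=O | intermediate
6 | methyl (2S,3R)-3-hydroxy-2-{[(4-methoxybenzyl)oxy]methyl}pent-4-enoate | C=C[C@@H](O)[C@H](COCc1ccc(OC)cc1)C(=O)OC | intermediate
7 | methyl (2S,3R)-3-hydroxy-2-{[(4-methoxybenzyl)oxy]methyl}-2-methylpent-4-enoate | C=C[C@@H](O)[C@@](C)(C(=O)OC)COCc1ccc(OC)cc1 | intermediate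
8 | triethyl phosphonoacetate | CCOC(=O)CP(=O)(OCC)OCC | starting material
9 | benzyl 2-bromoethyl ether | BrCCOCc1ccccc1 | starting material
10 | ethyl 4-(benzyloxy)-2-(diethoxyphosphoryl)butanoate (racemic) | CCOC(=O)C(CCOCc1ccccc1)P(=O)(OCC)OCC | intermediate
11 | 4-(benzyloxy)-2-(diethoxyphosphoryl)butanoic acid (racemic) | OC(=O)C(CCOCc1ccccc1)P(=O)(OCC)OCC | intermediate
12 | methyl (2S,3R)-3-{[4-(benzyloxy)-2-(diethoxyphosphoryl)butanoyl]oxy}-2-{[(4-methoxybenzyl)oxy]methyl}-2-methylpent-4-enoate (both epimers at the phosphorus-bearing carbon) | C=C[C@@H](OC(=O)C(CCOCc1ccccc1)P(=O)(OCC)OCC)[C@@](C)(C(=O)OC)COCc1ccc(OC)cc1 | intermediate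
13 | methyl (2S,3R)-3-{[4-(benzyloxy)-2-(diethoxyphosphoryl)butanoyl]oxy}-2-(hydroxymethyl)-2-methylpent-4-enoate | C=C[C@@H](OC(=O)C(CCOCc1ccccc1)P(=O)(OCC)OCC)[C@@](C)(C(=O)OC)CO | intermediate
14 | methyl (2R,3R)-3-{[4-(benzyloxy)-2-(diethoxyphosphoryl)butanoyl]oxy}-2-formyl-2-methylpent-4-enoate | C=C[C@@H](OC(=O)C(CCOCc1ccccc1)P(=O)(OCC)OCC)[C@@](C)(C(=O)OC)C=O | intermediate
15 | methyl (2R,3S)-5-[2-(benzyloxy)ethyl]-2-ethenyl-3-methyl-6-oxo-3,6-dihydro-2H-pyran-3-carboxylate (unsaturated δ-lactone; C18 methyl cis to the C3 vinyl group) | O=C1O[C@H](C=C)[C@@](C)(C(=O)OC)C=C1CCOCc1ccccc1 | intermediate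
16 | trimethylsilyl ketene acetal of the C5-vinyl lactone (C10=C20 silyl enol ether; C5 vinyl trans to the C3 vinyl group; not isolated) | c1ccccc1COCCC1=C(O[Si](C)(C)C)O[C@H](C=C)[C@@](C)(C(=O)OC)[C@H]1C=C | intermediate
17 | trimethylsilyl ester of acid 18 (not isolated) | c1ccccc1COCC[C@]1(C(=O)O[Si](C)(C)C)CC=C[C@@](C)(C(=O)OC)[C@H]1C=C | intermediate
18 | (1R,2S,3R)-1-[2-(benzyloxy)ethyl]-2-ethenyl-3-(methoxycarbonyl)-3-methylcyclohex-4-ene-1-carboxylic acid (ring A; C20 acid cis to the C19 ester, C5 vinyl trans to the C10 arm) | c1ccccc1COCC[C@]1(C(=O)O)CC=C[C@@](C)(C(=O)OC)[C@H]1C=C | intermediate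
19 | dimethyl (1R,2S,3R)-1-[2-(benzyloxy)ethyl]-2-ethenyl-3-methylcyclohex-4-ene-1,3-dicarboxylate | c1ccccc1COCC[C@]1(C(=O)OC)CC=C[C@@](C)(C(=O)OC)[C@H]1C=C | intermediate
20 | dimethyl (1R,2S,3R)-1-[2-(benzyloxy)ethyl]-2-(2-hydroxyethyl)-3-methylcyclohex-4-ene-1,3-dicarboxylate | c1ccccc1COCC[C@]1(C(=O)OC)CC=C[C@@](C)(C(=O)OC)[C@H]1CCO | intermediate
21 | dimethyl (1R,2R,3R)-1,2-bis(2-hydroxyethyl)-3-methylcyclohexane-1,3-dicarboxylate | OCC[C@]1(C(=O)OC)CCC[C@@](C)(C(=O)OC)[C@H]1CCO | intermediate
22 | 2,2'-[(1R,2R,3R)-1,3-bis(methoxycarbonyl)-3-methylcyclohexane-1,2-diyl]diacetic acid | OC(=O)C[C@]1(C(=O)OC)CCC[C@@](C)(C(=O)OC)[C@H]1CC(=O)O | intermediate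
23 | dimethyl (1R,2R,3R)-1,2-bis(2-methoxy-2-oxoethyl)-3-methylcyclohexane-1,3-dicarboxylate | COC(=O)C[C@]1(C(=O)OC)CCC[C@@](C)(C(=O)OC)[C@H]1CC(=O)OC | intermediate
24 | ring-B β-keto ester: trans-fused A/B hydrindanone, C8 ketone, methyl esters at C6, C4 (C19) and C10 (C20); C4, C5, C10 as in 23, C6 epimers and enol | O=C1C[C@]2(C(=O)OC)CCC[C@@](C)(C(=O)OC)[C@H]2C1C(=O)OC | intermediate
25 | 2-(2-bromoethyl)-2-methyl-1,3-dioxolane | CC1(CCBr)OCCO1 | starting material
26 | 24 alkylated at C9 with the 2-(2-methyl-1,3-dioxolan-2-yl)ethyl chain (C6 and C9 epimers) | O=C1C(CCC2(C)OCCO2)[C@]3(C(=O)OC)CCC[C@@](C)(C(=O)OC)[C@H]3C1C(=O)OC | intermediate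
27 | 1,5-diketone: 24 carrying a 3-oxobutyl chain on C9 (not isolated) | O=C1C(CCC(C)=O)[C@]2(C(=O)OC)CCC[C@@](C)(C(=O)OC)[C@H]2C1C(=O)OC | intermediate
28 | tricyclic enone triester: rings A, B and C, C13 ketone conjugated to C8=C14, H9 on the face of H5, C7 ester trans to C4 | O=C1CC[C@H]2[C@]3(C(=O)OC)CCC[C@@](C)(C(=O)OC)[C@H]3[C@H](C(=O)OC)C2=C1 | intermediate
29 | C8-propargyl C13-ketone triester: cis-fused rings B and C, propargyl on the face of H9 | C#CC[C@]23CC(=O)CC[C@H]2[C@]1(C(=O)OC)CCC[C@@](C)(C(=O)OC)[C@H]1[C@@H]3C(=O)OC | intermediate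
30 | trimethyl ent-13-hydroxygibberell-16-ene-7,19,20-trioate (trimethyl ester of the target) | C=C1C[C@]23C[C@@]1(O)CC[C@H]2[C@]1(C(=O)OC)CCC[C@@](C)(C(=O)OC)[C@H]1[C@@H]3C(=O)OC | intermediate
31 | ent-13-hydroxygibberell-16-ene-7,19,20-trioic acid (the target gibberellin triacid) | C=C1C[C@]23C[C@@]1(O)CC[C@H]2[C@]1(C(=O)O)CCC[C@@](C)(C(=O)O)[C@H]1[C@@H]3C(=O)O | target

**Step count and risks**

Total steps: 22. Longest linear sequence: 20 steps (steps 1–4 and 7–22; steps 5 and 6 make the phosphonate acid 11).

Steps most likely to fail: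

Step 11 (carries the proposed new method). The Grignard reagent may attack the lactone carbonyl or open the allylic carboxylate by SN2′ while 1,4-addition at the neopentyl C5 is slow or takes the wrong face, and the labile trimethylsilyl ketene acetal may be lost before it rearranges. The fallback separates the two events with known chemistry and sets out from 15. Lithium divinylcuprate, (CH2=CH)2CuLi, with BF3·OEt2 in Et2O at −78 °C and an aqueous NH4Cl quench should give the saturated lactone, methyl 5-[2-(benzyloxy)ethyl]-2,4-diethenyl-3-methyl-6-oxooxane-3-carboxylate F1. Its only α-hydrogen, at C10, would be removed with KN(SiMe3)2 in the presence of TBSCl (THF/HMPA, −78 °C) to give the more robust tert-butyldimethylsilyl ketene acetal F2. Heating in toluene at 110 °C should then give the tert-butyldimethylsilyl ester F3 by the known lactone-enolate Claisen rearrangement, and mild acid hydrolysis returns to the route at 18.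

Step 18. C-alkylation at the neopentyl C9 by a β-branched bromide may be slow, so that O-alkylation or loss of HBr from 25 takes over. The fallback sets out from 24 and replaces the SN2 step by a Lewis-acid Michael addition. Silylation (Et3N, TMSCl; then LiN(i-Pr)2, TMSCl, −78 °C) should give the 1,3-bis(trimethylsilyloxy)diene F4. Mukaiyama–Michael addition of its terminal carbon (C9) to methyl vinyl ketone (TiCl4, CH2Cl2, −78 °C) and aqueous work-up should give the diketone 27, here isolated, from which the route continues with the cyclodehydration of step 19.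

Step 20. The stannane may transfer its wrong terminus (allenyl ketone), or protodestannylation and enolisation toward C6 may outrun addition at the fully substituted C8. The fallback sets out from 28 and builds ring D by the classical pinacol route. Sakurai allylation (allyltrimethylsilane, TiCl4, CH2Cl2, −78 °C) should give the C8-allyl ketone F5. Ozonolysis (O3, CH2Cl2/MeOH, −78 °C; Me2S) should give the keto aldehyde F6, and SmI2-mediated pinacol coupling of C13 with C16 (THF, t-BuOH) the 13,16-diol F7. Swern oxidation of the secondary hydroxyl should give the 16-ketone F8, and Wittig methylenation (Ph3PCH3Br, KOt-Bu, THF) rejoins the route at 30.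

**Further compounds**

F1 | step 11 | saturated lactone: methyl 5-[2-(benzyloxy)ethyl]-2,4-diethenyl-3-methyl-6-oxooxane-3-carboxylate (4-vinyl trans to 2-vinyl, C5 epimers) | c1ccccc1COCCC1C(=O)O[C@H](C=C)[C@@](C)(C(=O)OC)[C@H]1C=C
F2 | step 11 | tert-butyldimethylsilyl ketene acetal of F1 | c1ccccc1COCCC1=C(O[Si](C)(C)C(C)(C)C)O[C@H](C=C)[C@@](C)(C(=O)OC)[C@H]1C=C
F3 | step 11 | tert-butyldimethylsilyl ester of acid 18 | c1ccccc1COCC[C@]1(C(=O)O[Si](C)(C)C(C)(C)C)CC=C[C@@](C)(C(=O)OC)[C@H]1C=C
F4 | step 18 | 1,3-bis(trimethylsilyloxy)diene of β-keto ester 24 (C8=C9 silyl enol ether and C6=C7 silyl ketene acetal) | C[Si](C)(C)OC1=C[C@]2(C(=O)OC)CCC[C@@](C)(C(=O)OC)[C@H]2C1=C(OC)O[Si](C)(C)C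
F5 | step 20 | C8-allyl C13-ketone triester | C=CC[C@]23CC(=O)CC[C@H]2[C@]1(C(=O)OC)CCC[C@@](C)(C(=O)OC)[C@H]1[C@@H]3C(=O)OC
F6 | step 20 | keto aldehyde: C8-(2-oxoethyl) C13-ketone triester | O=CC[C@]23CC(=O)CC[C@H]2[C@]1(C(=O)OC)CCC[C@@](C)(C(=O)OC)[C@H]1[C@@H]3C(=O)OC
F7 | step 20 | 13,16-dihydroxy-17-nor triester (C16 epimers) | OC1C[C@]23C[C@@]1(O)CC[C@H]2[C@]1(C(=O)OC)CCC[C@@](C)(C(=O)OC)[C@H]1[C@@H]3C(=O)OC
F8 | step 20 | 13-hydroxy-16-oxo-17-nor triester | O=C1C[C@]23C[C@@]1(O)CC[C@H]2[C@]1(C(=O)OC)CCC[C@@](C)(C(=O)OC)[C@H]1[C@@H]3C(=O)OC
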